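**Strategy.** The route rests on carrying C18 as a ring atom: ring A (C1–C5, C10) is first closed by metathesis as a seven-membered ring in which the future C18 (C3a) sits between C3 and C4 as part of a C3a=C4(CH3) alkene. Epoxidation and a Lewis-acid epoxide–aldehyde rearrangement then shift C3 from C3a to C4, contracting the ring to the cyclohexane and creating the C4 quaternary stereocentre with its axial C19 methyl and equatorial C18 aldehyde in one operation. The precursor is a carvone-derived trans-fused bicyclo[5.4.0]undecadienone epoxide; ring B (C8, C9) and the side chain (C13 from an Evans alkylation) are elaborated afterwards.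

Key step: step 5

Remark on conventions: locants are labdane locants (C1–C20); C3a is the extra ring carbon between C3 and C4 in the seven-membered precursors (it becomes C18). "Me-face" is the face of the bicycle carrying the angular C10 methyl, "H-face" the face of H-5; the SMILES carry the absolute configuration (target: 4S,5S,8S,9S,10R,13S).

**Route**

Step 1
Reactants: 1 (S)-(+)-carvone
Product: 3 (5S,6RS)-2,6-dimethyl-5-(prop-1-en-2-yl)cyclohex-2-en-1-one, via lithium dienolate of carvone 2 (not isolated)
Conditions: LDA, THF, −78 °C; MeI, −78 → −20 °C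
Reagents that add atoms: iodomethane, CI
Why: Kinetic α′-deprotonation of the cross-conjugated enone and C-methylation (enolate alkylation); the new centre is left uncontrolled because it is re-enolised in step 2.

Step 2
Reactants: 3 (5S,6RS)-2,6-dimethyl-5-(prop-1-en-2-yl)cyclohex-2-en-1-one
Product: 5 (5R,6R)-2,6-dimethyl-6-(pent-4-en-1-yl)-5-(prop-1-en-2-yl)cyclohex-2-en-1-one, via lithium enolate of 6-methylcarvone 4 (not isolated)
Conditions: LDA, THF, −78 → 0 °C; 5-iodopent-1-ene, DMPU, −78 °C → rt
Reagents that add atoms: 5-iodopent-1-ene, C=CCCCI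
Why: Enolate alkylation that makes quaternary C10; the electrophile should enter anti to the neighbouring isopropenyl group (1,2-induction from C5), so pentenyl ends trans and CH3 cis to isopropenyl, the arrangement of a trans ring fusion.

Step 3
Reactants: 5 (5R,6R)-2,6-dimethyl-6-(pent-4-en-1-yl)-5-(prop-1-en-2-yl)cyclohex-2-en-1-one
Product: 6 A-homo dienone (trans-fused bicyclo[5.4.0]undecadienone: seven-membered ring C10–C1–C2–C3–C3a=C4(CH3)–C5; cyclohexenone C5–C6–C7=C8(CH3)–C9(=O)–C10(CH3); H-5 on the H-face)
Conditions: Grubbs II (5 mol %), toluene (5 mM), 80 °C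
Reagents that add atoms: none
Why: Ring-closing metathesis of the terminal alkene with the 1,1-disubstituted isopropenyl group across two trans-diequatorial tethers should give the trisubstituted cycloheptene, the electron-poor enone alkene staying inert.

Step 4
Reactants: 6 A-homo dienone
Product: 7 3a,4-epoxide of 6 with the oxygen on the H-face (anti to the C10 methyl)
Conditions: mCPBA, NaHCO3, CH2Cl2, 0 °C
Reagents that add atoms: 3-chloroperoxybenzoic acid, OOC(=O)c1cccc(Cl)c1
Why: Prilezhaev epoxidation is chemoselective for the electron-rich trisubstituted C3a=C4 alkene over the enone, and the peracid should approach anti to the angular methyl that shields the Me-face of C4.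

Step 5
Reactants: 7 H-face 3a,4-epoxide
Product: 8 ring-contracted keto aldehyde (trans-decalin; C9 ketone; C7=C8(CH3); C4 with CH3 on the Me-face and CHO on the H-face)
Conditions: MABR [methylaluminium bis(4-bromo-2,6-di-tert-butylphenoxide), 20 mol %], CH2Cl2, −78 → −20 °C
Reagents that add atoms: none
Why: The bulky aluminium Lewis acid binds the epoxide oxygen and the C4–O bond (tertiary terminus) ionises while the C3a–C3 ring bond migrates to C4 on the face opposite the departing oxygen and the oxygen lone pair closes to the C3a aldehyde, i.e. a Meinwald (semipinacol-type) epoxide–aldehyde rearrangement with 1,2-alkyl shift. The closest known reaction type is the Lewis-acid ring contraction of 1-methylcycloalkene oxides to 1-methylcycloalkanecarbaldehydes, for which bulky aluminium aryloxides are the promoters that favour carbon over hydride migration. Ring A is closed by a suprafacial 1,2-shift of C3 across the C3a–C4 bond (ring contraction seven to six, no separate cyclisation mode), and the expelled ring carbon C3a becomes the exocyclic C18 aldehyde. The only new stereocentre, quaternary C4, is set by the epoxide configuration: migration with inversion at C4 turns the H-face epoxide into CH3 on the Me-face (axial, syn to C20) and CHO on the H-face (equatorial). The step needs C3 to migrate in preference to H-3a (which would give the A-homo ketone) and to H-5 shift or proton loss; relief of seven-ring strain on forming the chair cyclohexane, the oxygen push available only to the C3a substituents and the steric demand of the Lewis acid are relied on for this, and the remote hindered enone should not interfere.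

Step 6
Reactants: 8 ring-contracted keto aldehyde
Product: 9 18-hydroxy enone (CHO of 8 reduced to CH2OH)
Conditions: NaBH4, EtOH/CH2Cl2, −78 → −40 °C
Reagents that add atoms: none
Why: Chemoselective borohydride reduction; at low temperature the aldehyde should be reduced well before the conjugated ketone flanked by quaternary C10.

Step 7
Reactants: 9 18-hydroxy enone
Product: 10 18-benzyloxy enone
Conditions: BnOC(=NH)CCl3, TfOH (cat.), CH2Cl2/cyclohexane, 0 °C → rt
Reagents that add atoms: benzyl 2,2,2-trichloroacetimidate, ClC(Cl)(Cl)C(=N)OCc1ccccc1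
Why: Acid-catalysed O-benzylation with the trichloroacetimidate works on hindered neopentyl alcohols without base, so the enone is not enolised, and it masks C18–OH until the last step.

Step 8
Reactants: 10 18-benzyloxy enone
Product: 11 18-benzyloxy 7,9(11)-diene (exocyclic C9=C11H2 conjugated with C7=C8)
Conditions: Ph3PCH3Br, KOt-Bu, toluene, 90 °C
Reagents that add atoms: methyltriphenylphosphonium bromide, C[P+](c1ccccc1)(c1ccccc1)c1ccccc1.[Br-]
Why: Wittig methylenation under forcing hot-toluene conditions is the established way to methylenate hindered ketones without α-hydrogens and installs C11.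

Step 9
Reactants: 11 18-benzyloxy 7,9(11)-diene
Product: 13 18-benzyloxy-7-en-11-ol (H-9 on the H-face; CH2OH equatorial on C9), via B-alkyl-9-BBN adduct 12 (not isolated)
Conditions: 9-BBN, THF, 0 → 40 °C; then NaOH, H2O2, 0 °C → rt
Reagents that add atoms: 9-borabicyclo[3.3.1]nonane, B1C2CCCC1CCC2 (its boron stays only in 12); hydrogen peroxide, OO
Why: Hydroboration–oxidation; 9-BBN should add boron to the terminal CH2 of the less hindered exocyclic alkene and deliver hydrogen to C9 from the H-face, anti to the adjacent axial C10 methyl, which sets C9 with the C11 arm equatorial while the trisubstituted C7=C8 alkene survives.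

Step 10
Reactants: 13 18-benzyloxy-7-en-11-ol
Product: 14 18-benzyloxy-7-en-11-al
Conditions: Dess–Martin periodinane, NaHCO3, CH2Cl2, 0 °C → rt
Reagents that add atoms: none
Why: Buffered Dess–Martin oxidation is neutral enough to give the β,γ-unsaturated aldehyde without moving the alkene into conjugation, and C9 keeps its thermodynamically preferred equatorial substituent.

Step 11
Reactants: 15 (4S)-4-benzyl-3-propanoyl-1,3-oxazolidin-2-one
Product: 17 tert-butyl (3R)-4-[(4S)-4-benzyl-2-oxo-1,3-oxazolidin-3-yl]-3-methyl-4-oxobutanoate, via sodium Z-enolate of the imide 16 (not isolated)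
Conditions: NaHMDS, THF, −78 °C; BrCH2CO2t-Bu, −78 → −40 °C
Reagents that add atoms: tert-butyl bromoacetate, BrCC(=O)OC(C)(C)C
Why: Evans asymmetric alkylation; the chelated Z-enolate is alkylated on the face opposite the benzyl group, which sets the future C13 stereocentre.

Step 12
Reactants: 17 alkylated imide
Product: 18 tert-butyl (3R)-4-hydroxy-3-methylbutanoate
Conditions: LiBH4, MeOH (1 equiv), Et2O, 0 °C
Reagents that add atoms: none
Why: Lithium borohydride cleaves the activated imide carbonyl reductively without touching the tert-butyl ester or epimerising the α-centre, and releases the auxiliary.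

Step 13
Reactants: 18 tert-butyl (3R)-4-hydroxy-3-methylbutanoate
Product: 19 tert-butyl (3R)-4-iodo-3-methylbutanoate
Conditions: I2, PPh3, imidazole, CH2Cl2, 0 °C → rt
Reagents that add atoms: iodine, II
Why: Appel-type (Garegg–Samuelsson) iodination of a primary alcohol; the stereocentre is not at the reacting carbon.

Step 14
Reactants: 19 tert-butyl (3R)-4-iodo-3-methylbutanoate
Product: 20 [(2R)-4-(tert-butoxy)-2-methyl-4-oxobutyl]triphenylphosphonium iodide
Conditions: PPh3, MeCN, reflux
Reagents that add atoms: triphenylphosphine, c1ccc(cc1)P(c1ccccc1)c1ccccc1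
Why: SN2 quaternisation of triphenylphosphine by the primary iodide gives the Wittig salt that carries C12–C16.

Step 15
Reactants: 14 18-benzyloxy-7-en-11-al; 20 phosphonium iodide
Product: 22 tert-butyl ester of the (11Z)-18-benzyloxy-7,11-dien-15-oic acid (full labdane carbon skeleton), via phosphorus ylide of the side chain 21 (not isolated)
Conditions: 20, NaHMDS, THF, −78 → 0 °C; then 14, −78 °C → rt
Reagents that add atoms: none
Why: Wittig olefination with a non-stabilised ylide forms the C11–C12 bond (Z expected, geometry irrelevant); the ylide carbon is deprotonated in preference to the ester α-position, and the C13 centre β to phosphorus is untouched.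

Step 16
Reactants: 22 (11Z)-diene ester
Product: 23 tert-butyl ester of the 18-benzyloxy-7-en-15-oic acid (C11–C12 saturated)
Conditions: 2-nitrobenzenesulfonyl hydrazide, Et3N, CH2Cl2, rt
Reagents that add atoms: none
Why: Diimide reduction saturates the 1,2-disubstituted alkene far faster than the trisubstituted ring alkene and does not migrate double bonds, so C9 and C13 are not scrambled.

Step 17
Reactants: 23 7-ene ester
Product: 24 7,8-epoxide with the oxygen on the H-face
Conditions: mCPBA, NaHCO3, CH2Cl2, 0 °C
Reagents that add atoms: 3-chloroperoxybenzoic acid, OOC(=O)c1cccc(Cl)c1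
Why: Prilezhaev epoxidation of the only remaining alkene from the H-face, anti to both the axial C10 methyl and the C9 side chain, fixes the C8–O bond.

Step 18
Reactants: 24 7,8-epoxide
Product: 25 18-benzyloxy-8,15-diol (C8: OH equatorial on the H-face and CH3 axial)
Conditions: LiAlH4, THF, 0 °C → reflux
Reagents that add atoms: none
Why: Hydride opens the trisubstituted epoxide by SN2 attack at the secondary C7, leaving the tertiary C8–O bond with its configuration, and the same reagent reduces the tert-butyl ester to the C15 primary alcohol.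

Step 19
Reactants: 25 18-benzyloxy-8,15-diol
Product: 26 15-O-(benzyl malonyl) derivative of 25
Conditions: HO2CCH2CO2Bn, DCC, DMAP (cat.), CH2Cl2, 0 °C
Reagents that add atoms: 3-(benzyloxy)-3-oxopropanoic acid, OC(=O)CC(=O)OCc1ccccc1
Why: Steglich esterification acylates only the primary C15–OH, since the tertiary C8–OH is inert and C18–OH is still benzylated.

Step 20
Reactants: 26 benzyl malonate
Product: 27 target, 3-{[(3S)-5-[(1S,2S,4aS,5S,8aR)-2-hydroxy-5-(hydroxymethyl)-2,5,8a-trimethyldecahydronaphthalen-1-yl]-3-methylpentyl]oxy}-3-oxopropanoic acid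
Conditions: H2 (1 atm), Pd/C, EtOAc, rt
Reagents that add atoms: none
Why: Hydrogenolysis removes the benzyl ether and the benzyl ester together under neutral conditions that leave the malonate half ester and the tertiary alcohol intact.

**Compound list**

1 | (S)-(+)-carvone, (5S)-2-methyl-5-(prop-1-en-2-yl)cyclohex-2-en-1-one | CC1=CC[C@@H](CC1=O)C(C)=C | starting material
2 | kinetic lithium dienolate of carvone (C1–OLi, C1=C6) | [Li]OC1=C[C@@H](C(C)=C)CC=C1C | intermediate
3 | (5S,6RS)-2,6-dimethyl-5-(prop-1-en-2-yl)cyclohex-2-en-1-one | CC1=CC[C@@H](C(C)C1=O)C(C)=C | intermediate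
4 | lithium enolate of 3 (C1=C6 bearing the 6-methyl) | [Li]OC1=C(C)[C@@H](C(C)=C)CC=C1C | intermediate
5 | (5R,6R)-2,6-dimethyl-6-(pent-4-en-1-yl)-5-(prop-1-en-2-yl)cyclohex-2-en-1-one | C=CCCC[C@]1(C)[C@@H](C(C)=C)CC=C(C)C1=O | intermediate
6 | A-homo dienone, 3,4a,9-trimethyl-1,4a,5,6,7,9a-hexahydro-4H-benzo[7]annulen-4-one (4a-CH3 and 9a-H trans) | CC1=CCCC[C@@]2(C)C(=O)C(C)=CC[C@H]12 | intermediate
7 | 3a,4-epoxide of 6, oxygen on the H-face | C[C@]12O[C@H]1CCC[C@@]3(C)C(=O)C(C)=CC[C@H]23 | intermediate
8 | ring-contracted keto aldehyde (trans-decalin; C9=O; C7=C8; C4: CH3 Me-face, CHO H-face) | O=C1[C@]2(C)CCC[C@](C)(C=O)[C@H]2CC=C1C | intermediate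
9 | 18-hydroxy enone | O=C1[C@]2(C)CCC[C@](C)(CO)[C@H]2CC=C1C | intermediate
10 | 18-benzyloxy enone | O=C1[C@]2(C)CCC[C@](C)(COCc3ccccc3)[C@H]2CC=C1C | intermediate
11 | 18-benzyloxy 7,9(11)-diene | C=C1[C@]2(C)CCC[C@](C)(COCc3ccccc3)[C@H]2CC=C1C | intermediate
12 | B-(C11-alkyl)-9-BBN adduct of 11 | B1(C[C@H]2[C@]3(C)CCC[C@](C)(COCc4ccccc4)[C@H]3CC=C2C)C2CCCC1CCC2 | intermediate
13 | 18-benzyloxy-7-en-11-ol (H-9 on the H-face) | OC[C@H]1[C@]2(C)CCC[C@](C)(COCc3ccccc3)[C@H]2CC=C1C | intermediate
14 | 18-benzyloxy-7-en-11-al | O=C[C@H]1[C@]2(C)CCC[C@](C)(COCc3ccccc3)[C@H]2CC=C1C | intermediate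
15 | (4S)-4-benzyl-3-propanoyl-1,3-oxazolidin-2-one | CCC(=O)N1[C@@H](Cc2ccccc2)COC1=O | starting material
16 | sodium (Z)-enolate of 15 | C/C=C(\O[Na])N1[C@@H](Cc2ccccc2)COC1=O | intermediate
17 | tert-butyl (3R)-4-[(4S)-4-benzyl-2-oxo-1,3-oxazolidin-3-yl]-3-methyl-4-oxobutanoate | C[C@H](CC(=O)OC(C)(C)C)C(=O)N1[C@@H](Cc2ccccc2)COC1=O | intermediate
18 | tert-butyl (3R)-4-hydroxy-3-methylbutanoate | C[C@H](CC(=O)OC(C)(C)C)CO | intermediate
19 | tert-butyl (3R)-4-iodo-3-methylbutanoate | C[C@H](CC(=O)OC(C)(C)C)CI | intermediate
20 | [(2R)-4-(tert-butoxy)-2-methyl-4-oxobutyl]triphenylphosphonium iodide | C[C@H](CC(=O)OC(C)(C)C)C[P+](c1ccccc1)(c1ccccc1)c1ccccc1.[I-] | intermediate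
21 | ylide of 20, tert-butyl (3R)-3-methyl-4-(triphenyl-λ5-phosphanylidene)butanoate | C[C@H](CC(=O)OC(C)(C)C)C=P(c1ccccc1)(c1ccccc1)c1ccccc1 | intermediate
22 | tert-butyl ester of the (11Z)-18-benzyloxy-7,11-dien-15-oic acid | C[C@H](CC(=O)OC(C)(C)C)/C=C\[C@H]1[C@]2(C)CCC[C@](C)(COCc3ccccc3)[C@H]2CC=C1C | intermediate
23 | tert-butyl ester of the 18-benzyloxy-7-en-15-oic acid | C[C@H](CC(=O)OC(C)(C)C)CC[C@H]1[C@]2(C)CCC[C@](C)(COCc3ccccc3)[C@H]2CC=C1C | intermediate
24 | 7,8-epoxide of 23, oxygen on the H-face | C[C@H](CC(=O)OC(C)(C)C)CC[C@H]1[C@]2(C)CCC[C@](C)(COCc3ccccc3)[C@H]2C[C@@H]4O[C@]14C | intermediate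
25 | 18-benzyloxy-8,15-diol | C[C@H](CCO)CC[C@H]1[C@]2(C)CCC[C@](C)(COCc3ccccc3)[C@H]2CC[C@]1(C)O | intermediate
26 | 15-O-(benzyl malonyl)-18-O-benzyl-8-ol | C[C@H](CCOC(=O)CC(=O)OCc4ccccc4)CC[C@H]1[C@]2(C)CCC[C@](C)(COCc3ccccc3)[C@H]2CC[C@]1(C)O | intermediate
27 | target, (4S,5S,8S,9S,10R,13S)-8,18-dihydroxylabdan-15-yl hydrogen malonate | C[C@H](CCOC(=O)CC(=O)O)CC[C@H]1[C@]2(C)CCC[C@](C)(CO)[C@H]2CC[C@]1(C)O | target

**Step count.** Total: 20 steps. Longest linear sequence: 16 steps (steps 1–10 and 15–20, from carvone).

**Steps most likely to fail**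

Step 5 – the hydride on C3a (or proton loss from the C4 cation) may outrun migration of C3, so that no ring contraction occurs. The fallback sets out from 7 and comes back at 9. Isomerisation of 7 under conditions chosen for hydride shift (a small hard Lewis acid such as SbF5) gives the A-homo 3a-ketone F1 (C4–H, either epimer). SO2Cl2 chlorinates its more substituted α-carbon C4 from the H-face to give the α-chloro ketone F2. NaOMe in Et2O then effects a Favorskii ring contraction (the C3 enolate closes onto C4 with inversion, and the cyclopropanone opens toward C3) to the decalin methyl ester F3 with CO2Me on the H-face. LiAlH4 reduces the ester and the enone carbonyl to the diol F4, and MnO2 reoxidises only the allylic C9 alcohol, giving 9.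

Step 8 – the ketone is flanked by a quaternary carbon and the ylide is basic, so addition may stall or γ-deprotonation may take over. The fallback sets out from 10 and comes back at 11 by a Peterson sequence: (trimethylsilyl)methyllithium with CeCl3 adds 1,2 to give the β-hydroxysilane F5, and catalytic TsOH in CH2Cl2 eliminates trimethylsilanol to the diene 11.

Step 4 – facial selectivity in the flexible seven-membered ring may be poor or reversed, which would invert C4 after step 5. The fallback sets out from 6 and comes back at 7. NBS in aqueous DME forms the bromonium ion on the face the peracid would have used, and water opens it at the tertiary C4 from the other face to give the bromohydrin F6. K2CO3 in MeOH closes it with inversion at C3a to the epoxide with oxygen on the H-face, 7.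

Further compounds
F1 | step 5 | A-homo 3a-ketone (C3a=O, C4–H, both C4 epimers) | CC1C(=O)CCC[C@@]2(C)C(=O)C(C)=CC[C@H]12
F2 | step 5 | 4-chloro A-homo 3a-ketone (Cl on the H-face) | C[C@]1(Cl)C(=O)CCC[C@@]2(C)C(=O)C(C)=CC[C@H]12
F3 | step 5 | decalin enone methyl ester (C4: CH3 Me-face, CO2CH3 H-face) | O=C1[C@]2(C)CCC[C@](C)(C(=O)OC)[C@H]2CC=C1C
F4 | step 5 | 9,18-diol (C9 carbinol, both epimers) | OC1[C@]2(C)CCC[C@](C)(CO)[C@H]2CC=C1C
F5 | step 8 | 9-hydroxy-9-[(trimethylsilyl)methyl] adduct of 10 (both C9 epimers) | C[Si](C)(C)CC1(O)[C@]2(C)CCC[C@](C)(COCc3ccccc3)[C@H]2CC=C1C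
F6 | step 4 | bromohydrin of 6 (C3a–Br on the Me-face, C4–OH on the H-face) | Br[C@@H]1CCC[C@@]2(C)C(=O)C(C)=CC[C@@H]2[C@@]1(C)O
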